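Readings and results were generated by integration from invented constants, and the scatter is random.

The amounts matter first: Thursday's run held 0.15 M of protic impurity against 0.45 M of starting material, and the new flask holds 0.150 M against 0.30 M.

- Thursday's: starting material 0.45 M; partner 1.1 equiv; protic impurity 0.15 M; run made earlier
- flask: starting material 0.30 M; partner 1.10 equiv; protic impurity 0.150 M; time 4.0 d

- Thursday's (time / h: target / %, starting material / %): 5.00: 4.2, 49.4; 10.0: 6.6, 37.0; 15.0: 6.8, 29.6; 20.0: 10.5, 25.1; 25.0: 10.3, 20.2; 30.0: 9.9, 19.4

(scatter of a reading: 1 percentage point)

- the analysis behind the earlier runs scatters by 1 percentage point, standard deviation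

* the best time, 4.0 d at the latest, for target
* the amount of target, in percent of the starting material charged, at that time

Thursday's starting material lost 50.6% of its charge by 5.00 h, but 12 percentage points in the next 5.00 h, which reads as a fast early toll. The reckoning here assumes that each protic impurity takes one starting material. That leaves a free share φ, the part of the charge not quenched: 66.7% on Thursday and 50.0% in the new flask.

Thursday's target stayed level within the scatter from 20.0 h to 30.0 h, with a mean reading of 10.2%. This gives Y, the target per free share, as 15.3%.

Turned round, at equal Y the new flask could beat Thursday's plateau if its φ were above Thursday's, but it stands lower. This reckoning therefore expects about 7.67% in the new flask; taking Thursday's level stretch over unchanged, which is an assumption, it places the best time between 0.83 d and 1.2 d. The forecast differs, giving 15% at 4 d: “Target should keep creeping upward”.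

The new flask gives 8.01% at 1.05 d.

    partner → second intermediate (k = 0.140 h⁻¹)
    starting material + protic impurity → quenched substrate (k = 11.0 M⁻¹ h⁻¹)
    2 second intermediate → homo product (k = 0.560 M⁻¹ h⁻¹)
    starting material + target → side product (k = 0.170 M⁻¹ h⁻¹)
    open intermediate + second intermediate ⇌ target (K = 7.00 M⁻¹, k = 0.490 M⁻¹ h⁻¹)
    starting material ⇌ open intermediate (K = 2.00, k = 0.0650 h⁻¹)

At that time the new flask holds 50.0% as quenched substrate, level with the impurity's 50.0% of the charge, and protic impurity stands at 0%. Its Y comes to 16.0%, against 15.3% read from Thursday's run. The neighbour charged with 0.75 M of starting material has φ of 80.0%, for which Y from Thursday's gives 12.2%, and that neighbour reaches 11.8%.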